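**Plan**

- Retrosynthesis first removes the phenol silyl ether, then opens ring B (C4–C10) at its only alkene. This is the trisubstituted C6=C7 bond between the C5 carbinol ester and the C8 ketone, and it is cut by ring-closing metathesis to a C5 vinyl aroate and a C8 isopropenyl ketone carried on ring A.
- The diene is then cut at the C5 and C1 esters, at C8–C7 (Weinreb amide plus isopropenyl Grignard), at C1–H, at C3–O, at C10–C9 and C10–CH3 (two enolate alkylations), at C3–isopropyl (Stork–Danheiser) and at C4–C5 (aldol with acrolein). This leads back to 3-ethoxycyclopent-2-en-1-one.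
- Forward, ring A is present from the start. Its substituents are joined in the order C4–C5, C3–isopropyl, C10–CH3, C10–C9, C8–C7, the two esters are placed, and ring B is closed in the penultimate step.
- Stereochemistry: an anti aldol fixes C4 and C5 relative to each other and a Sharpless kinetic resolution makes them absolute. C10 (alkylation) and C3 (nucleophilic epoxidation) are set on the face opposite the C4 side chain, and C1 is set by hydride delivery from the C3 hydroxyl.

Key step: step 15

Remark: locants C1–C10 in the prose are those of the target skeleton (ring A = C1, C2, C3, C4, C10; ring B = C4–C10); the hindered tertiary C3 hydroxyl is carried unprotected from step 8 onwards, on the assumption that it is tolerated by the Grignard, acylation and metathesis steps.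

**Route**

Step 1
Reactants: 1 3-ethoxycyclopent-2-en-1-one; 2 acrolein
Product: 4 rac-(5R)-3-ethoxy-5-[(1R)-1-hydroxyprop-2-en-1-yl]cyclopent-2-en-1-one (racemic anti aldol), via lithium enolate 3 (not isolated)
Conditions: LiN(iPr)2, THF, −78 °C; then 2, −78 °C; AcOH quench at −78 °C
Reagents that add atoms: none
Why: Kinetic deprotonation of the vinylogous ester at the α′ carbon gives the cross-conjugated lithium enolate, which is ring-locked in the E geometry and should add 1,2 to acrolein through a Zimmerman–Traxler chair (lithium aldol reaction) to favour the anti C4/C5 relationship, the minor syn isomer being removed by chromatography.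

Step 2
Reactants: 4 racemic anti aldol
Product: 5 (5R)-3-ethoxy-5-[(1R)-1-hydroxyprop-2-en-1-yl]cyclopent-2-en-1-one
Conditions: Ti(OiPr)4 (0.2 equiv), D-(−)-diisopropyl tartrate (0.25 equiv), t-BuOOH (0.6 equiv), 4 Å MS, CH2Cl2, −20 °C
Reagents that add atoms: none
Why: Sharpless kinetic resolution of a secondary allylic alcohol: with the titanium complex of D-(−)-diisopropyl tartrate the (4S,5S) enantiomer is epoxidised much faster and becomes a separable epoxy alcohol, so the (4R,5R) alcohol should be recovered in high enantiomeric purity at a little over half conversion, which fixes the absolute configuration of C4 and C5.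

Step 3
Reactants: 5 (4R,5R) aldol
Product: 6 (5R)-5-[(1R)-1-(tert-butyldimethylsilyloxy)prop-2-en-1-yl]-3-ethoxycyclopent-2-en-1-one
Conditions: TBSCl, imidazole, DMF, 23 °C
Reagents that add atoms: tert-butyldimethylsilyl chloride, CC(C)(C)[Si](C)(C)Cl
Why: Standard silyl ether formation caps the aldol hydroxyl so that it can neither undergo retro-aldol cleavage nor quench the organometallic and enolate steps that follow, and no stereocentre is touched.

Step 4
Reactants: 6 silyl-protected vinylogous ester; 7 isopropylmagnesium chloride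
Product: 9 (4S)-4-[(1R)-1-(tert-butyldimethylsilyloxy)prop-2-en-1-yl]-3-(propan-2-yl)cyclopent-2-en-1-one, via tertiary carbinol 8 (not isolated)
Conditions: 7, CeCl3, THF, −78 to 0 °C; then 1 M HCl, THF, 0 to 23 °C
Reagents that add atoms: water, O
Why: Stork–Danheiser enone transposition: the weakly basic organocerium reagent adds 1,2 to the hindered vinylogous ester carbonyl without enolising it, and aqueous acid then hydrolyses the enol ether and eliminates the tertiary hydroxyl, which places the isopropyl group on C3 next to the untouched C4 stereocentre and frees C10 as the new α′ position.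

Step 5
Reactants: 9 4-substituted 3-isopropylcyclopentenone
Product: 11 (4S)-4-[(1R)-1-(tert-butyldimethylsilyloxy)prop-2-en-1-yl]-5-methyl-3-(propan-2-yl)cyclopent-2-en-1-one (both epimers at the methyl-bearing carbon), via lithium enolate 10 (not isolated)
Conditions: LiN(iPr)2, THF, −78 °C; then MeI, −78 to −40 °C
Reagents that add atoms: iodomethane, CI
Why: Kinetic α′-deprotonation of the enone and C-methylation of the cross-conjugated enolate (enolate alkylation) installs the C10 methyl group, and the C10 configuration formed here is immaterial because the centre is made planar again in the next step.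

Step 6
Reactants: 11 α′-methyl enone; 12 2-bromo-N-methoxy-N-methylacetamide
Product: 14 2-[(1S,2R)-2-[(1R)-1-(tert-butyldimethylsilyloxy)prop-2-en-1-yl]-1-methyl-5-oxo-3-(propan-2-yl)cyclopent-3-en-1-yl]-N-methoxy-N-methylacetamide, via lithium enolate 13 (not isolated)
Conditions: LiN(iPr)2, THF, −78 °C; then 12, DMPU, −78 to −20 °C
Reagents that add atoms: none
Why: A second kinetic α′-enolate alkylation (substitution at the activated primary bromide of the α-halo amide) creates the quaternary C10 centre, the electrophile entering the planar enolate on the face opposite the bulky C4 silyloxyallyl group so that the acetamide arm ends up trans and the methyl group cis to the C4 side chain.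

Step 7
Reactants: 14 quaternary enone
Product: 15 2-[(1R,2R,3S,5R)-2-[(1R)-1-(tert-butyldimethylsilyloxy)prop-2-en-1-yl]-3-methyl-4-oxo-1-(propan-2-yl)-6-oxabicyclo[3.1.0]hexan-3-yl]-N-methoxy-N-methylacetamide
Conditions: 30% H2O2, 2 M NaOH, MeOH, 0 to 23 °C
Reagents that add atoms: hydrogen peroxide, OO
Why: Weitz–Scheffer nucleophilic epoxidation: hydroperoxide anion adds to the enone β-carbon C3 from the face opposite the neighbouring C4 side chain and the enolate closes the oxirane, which sets the C3 oxygen trans to the C4 side chain while the isolated vinyl group, the amide and the silyl ether are left alone.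

Step 8
Reactants: 15 epoxy ketone
Product: 16 2-[(1S,2R,3R)-2-[(1R)-1-(tert-butyldimethylsilyloxy)prop-2-en-1-yl]-3-hydroxy-1-methyl-5-oxo-3-(propan-2-yl)cyclopentyl]-N-methoxy-N-methylacetamide
Conditions: SmI2 (2.5 equiv), THF/MeOH, −90 °C
Reagents that add atoms: none
Why: Reductive opening of an α,β-epoxy ketone with SmI2: electron transfer to the ketone cleaves the Cα–O bond and methanol protonates the samarium enolate to give the β-hydroxy ketone with the C3 configuration retained, a process far faster at −90 °C than any reduction of the amide N–O bond or the allylic ether.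

Step 9
Reactants: 16 β-hydroxy ketone
Product: 17 2-[(1S,2R,3R,5S)-2-[(1R)-1-(tert-butyldimethylsilyloxy)prop-2-en-1-yl]-3,5-dihydroxy-1-methyl-3-(propan-2-yl)cyclopentyl]-N-methoxy-N-methylacetamide
Conditions: Me4NBH(OAc)3, MeCN/AcOH (1:1), −30 to −20 °C
Reagents that add atoms: none
Why: Evans–Saksena hydroxyl-directed reduction: the C3 hydroxyl exchanges onto boron and the resulting alkoxyborohydride delivers hydride intramolecularly to the C1 carbonyl on the face of the C3 oxygen, which should give the 1,3-anti diol with the new C1 hydroxyl cis to the C10 methyl group.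

Step 10
Reactants: 17 diol Weinreb amide; 18 isopropenylmagnesium bromide
Product: 19 1-[(1S,2R,3R,5S)-2-[(1R)-1-(tert-butyldimethylsilyloxy)prop-2-en-1-yl]-3,5-dihydroxy-1-methyl-3-(propan-2-yl)cyclopentyl]-3-methylbut-3-en-2-one
Conditions: 18 (4 equiv), THF, −40 to 0 °C; aq NH4Cl
Reagents that add atoms: none
Why: Weinreb ketone synthesis: after excess reagent has deprotonated the two hydroxyl groups, the Grignard reagent adds once to the N-methoxy-N-methylamide and the magnesium-chelated tetrahedral adduct survives until the quench, so the isopropenyl ketone is released only on work-up and over-addition is avoided.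

Step 11
Reactants: 19 isopropenyl ketone diol
Product: 20 (1S,2S,3R,4R)-3-[(1R)-1-(tert-butyldimethylsilyloxy)prop-2-en-1-yl]-4-hydroxy-2-methyl-2-(3-methyl-2-oxobut-3-en-1-yl)-4-(propan-2-yl)cyclopentyl acetate
Conditions: Ac2O, pyridine, DMAP (cat.), CH2Cl2, 0 to 23 °C
Reagents that add atoms: acetic anhydride, CC(=O)OC(C)=O
Why: Chemoselective DMAP-catalysed acetylation (nucleophilic acyl transfer) of the secondary C1 hydroxyl, since the tertiary C3 hydroxyl is shielded by the isopropyl group and the C4 side chain and should not react under these conditions.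

Step 12
Reactants: 20 C1 acetate
Product: 21 (1S,2S,3R,4R)-4-hydroxy-3-[(1R)-1-hydroxyprop-2-en-1-yl]-2-methyl-2-(3-methyl-2-oxobut-3-en-1-yl)-4-(propan-2-yl)cyclopentyl acetate
Conditions: HF·pyridine, pyridine, THF, 0 to 23 °C
Reagents that add atoms: none
Why: Fluoride-mediated cleavage of the silyl ether under buffered, weakly acidic conditions frees the C5 hydroxyl without touching the acetate, the enone or the tertiary alcohol and without acyl migration.

Step 13
Reactants: 22 4-hydroxybenzoic acid
Product: 24 4-(tert-butyldimethylsilyloxy)benzoic acid, via bis-silylated acid 23 (not isolated)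
Conditions: TBSCl (2.3 equiv), imidazole, DMF, 23 °C; then AcOH/H2O/THF, 23 °C
Reagents that add atoms: tert-butyldimethylsilyl chloride, CC(C)(C)[Si](C)(C)Cl
Why: Exhaustive silylation followed by selective hydrolysis of the labile silyl ester, a routine two-stage protection, leaves the phenol masked as its aryl silyl ether and the carboxylic acid free for coupling.

Step 14
Reactants: 21 C5 allylic alcohol; 24 4-(tert-butyldimethylsilyloxy)benzoic acid
Product: 25 (1R)-1-[(1R,2S,3S,5R)-3-acetoxy-5-hydroxy-2-methyl-2-(3-methyl-2-oxobut-3-en-1-yl)-5-(propan-2-yl)cyclopentyl]prop-2-en-1-yl 4-(tert-butyldimethylsilyloxy)benzoate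
Conditions: EDC·HCl, DMAP, CH2Cl2, 0 to 23 °C
Reagents that add atoms: none
Why: Steglich esterification: DMAP transfers the carbodiimide-activated acid to the secondary allylic C5 hydroxyl with retention at C5, while the hindered tertiary C3 hydroxyl stays free.

Step 15
Reactants: 25 ring A diene (C5 vinyl aroate, C8 isopropenyl ketone)
Product: 26 (1S,3R,3aR,4R,8aS)-1-acetoxy-3-hydroxy-6,8a-dimethyl-7-oxo-3-(propan-2-yl)-1,2,3,3a,4,7,8,8a-octahydroazulen-4-yl 4-(tert-butyldimethylsilyloxy)benzoate
Conditions: second-generation Hoveyda–Grubbs catalyst RuCl2(SIMes)(=CH–C6H4-2-OiPr) (10 mol%), toluene (0.003 M), 80 °C, argon sparge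
Reagents that add atoms: none
Why: The catalyst exchanges its isopropoxybenzylidene ligand for the monosubstituted C5 vinyl group, the resulting ruthenium alkylidene adds across the C8 isopropenyl alkene to give a ruthenacyclobutane, and cycloreversion releases the C6=C7 bond and a ruthenium methylidene that carries the chain with loss of ethene. The closest known reaction type is ring-closing metathesis of a terminal alkene onto an α-methylene ketone, which gives 2-methylcycloalk-2-enones including seven-membered ones. Ring B closes as a seven-membered carbocycle by joining the alkene termini of two arms that sit trans on the adjacent ring A carbons C4 and C10, so the trans ring fusion is already built in and the arms can reach each other without strain. No stereocentre is formed, and the ring size enforces the cis ring alkene. The step needs initiation at the vinyl group and cyclisation in preference to dimerisation: the electron-poor 1,1-disubstituted enone alkene neither loads the catalyst nor homodimerises, the allylic oxygen is masked as the aroate so that it does not bind ruthenium strongly or allow isomerisation to a ketone, and high dilution favours ring closure. The free tertiary C3 hydroxyl, the acetate and the aryl silyl ether are inert to the catalyst.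

Step 16
Reactants: 26 silyl-protected target
Product: 27 (1S,3R,3aR,4R,8aS)-1-acetoxy-3-hydroxy-6,8a-dimethyl-7-oxo-3-(propan-2-yl)-1,2,3,3a,4,7,8,8a-octahydroazulen-4-yl 4-hydroxybenzoate (CNP0087181.1)
Conditions: Bu4NF, AcOH, THF, 0 °C
Reagents that add atoms: none
Why: Fluoride cleavage of an aryl silyl ether is fast at 0 °C, and buffering with acetic acid keeps the medium too weakly basic for ester cleavage, acyl migration or conjugate addition of the C3 hydroxyl to the enone, so the target should be released unchanged.

**Compound list**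

1 | 3-ethoxycyclopent-2-en-1-one | CCOC1=CC(=O)CC1 | starting material
2 | acrolein (prop-2-enal) | C=CC=O | starting material
3 | lithium 4-ethoxycyclopenta-1,4-dien-1-olate (kinetic enolate of 1, not isolated) | CCOC1=CC(O[Li])=CC1 | intermediate
4 | rac-(5R)-3-ethoxy-5-[(1R)-1-hydroxyprop-2-en-1-yl]cyclopent-2-en-1-one (racemic anti aldol, both enantiomers written) | CCOC1=CC(=O)[C@@H]([C@H](O)C=C)C1.CCOC1=CC(=O)[C@H]([C@@H](O)C=C)C1 | intermediate
5 | (5R)-3-ethoxy-5-[(1R)-1-hydroxyprop-2-en-1-yl]cyclopent-2-en-1-one | CCOC1=CC(=O)[C@@H]([C@H](O)C=C)C1 | intermediate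
6 | (5R)-5-[(1R)-1-(tert-butyldimethylsilyloxy)prop-2-en-1-yl]-3-ethoxycyclopent-2-en-1-one | CCOC1=CC(=O)[C@@H]([C@H](O[Si](C)(C)C(C)(C)C)C=C)C1 | intermediate
7 | isopropylmagnesium chloride | CC(C)[Mg]Cl | starting material
8 | (5R)-5-[(1R)-1-(tert-butyldimethylsilyloxy)prop-2-en-1-yl]-3-ethoxy-1-(propan-2-yl)cyclopent-2-en-1-ol (both carbinol epimers, not isolated) | CCOC1=CC(O)(C(C)C)[C@@H]([C@H](O[Si](C)(C)C(C)(C)C)C=C)C1 | intermediate
9 | (4S)-4-[(1R)-1-(tert-butyldimethylsilyloxy)prop-2-en-1-yl]-3-(propan-2-yl)cyclopent-2-en-1-one | O=C1C=C(C(C)C)[C@@H]([C@H](O[Si](C)(C)C(C)(C)C)C=C)C1 | intermediate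
10 | lithium (3S)-3-[(1R)-1-(tert-butyldimethylsilyloxy)prop-2-en-1-yl]-4-(propan-2-yl)cyclopenta-1,4-dien-1-olate (not isolated) | [Li]OC1=C[C@H]([C@H](O[Si](C)(C)C(C)(C)C)C=C)C(C(C)C)=C1 | intermediate
11 | (4S)-4-[(1R)-1-(tert-butyldimethylsilyloxy)prop-2-en-1-yl]-5-methyl-3-(propan-2-yl)cyclopent-2-en-1-one (both epimers at the methyl-bearing carbon) | O=C1C=C(C(C)C)[C@@H]([C@H](O[Si](C)(C)C(C)(C)C)C=C)C1C | intermediate
12 | 2-bromo-N-methoxy-N-methylacetamide | CON(C)C(=O)CBr | starting material
13 | lithium (3R)-3-[(1R)-1-(tert-butyldimethylsilyloxy)prop-2-en-1-yl]-2-methyl-4-(propan-2-yl)cyclopenta-1,4-dien-1-olate (not isolated) | [Li]OC1=C(C)[C@H]([C@H](O[Si](C)(C)C(C)(C)C)C=C)C(C(C)C)=C1 | intermediate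
14 | 2-[(1S,2R)-2-[(1R)-1-(tert-butyldimethylsilyloxy)prop-2-en-1-yl]-1-methyl-5-oxo-3-(propan-2-yl)cyclopent-3-en-1-yl]-N-methoxy-N-methylacetamide | O=C1C=C(C(C)C)[C@@H]([C@H](O[Si](C)(C)C(C)(C)C)C=C)[C@]1(C)CC(=O)N(C)OC | intermediate
15 | 2-[(1R,2R,3S,5R)-2-[(1R)-1-(tert-butyldimethylsilyloxy)prop-2-en-1-yl]-3-methyl-4-oxo-1-(propan-2-yl)-6-oxabicyclo[3.1.0]hexan-3-yl]-N-methoxy-N-methylacetamide | O=C1[C@@H]2O[C@]2(C(C)C)[C@@H]([C@H](O[Si](C)(C)C(C)(C)C)C=C)[C@]1(C)CC(=O)N(C)OC | intermediate
16 | 2-[(1S,2R,3R)-2-[(1R)-1-(tert-butyldimethylsilyloxy)prop-2-en-1-yl]-3-hydroxy-1-methyl-5-oxo-3-(propan-2-yl)cyclopentyl]-N-methoxy-N-methylacetamide | O=C1C[C@@](O)(C(C)C)[C@@H]([C@H](O[Si](C)(C)C(C)(C)C)C=C)[C@]1(C)CC(=O)N(C)OC | intermediate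
17 | 2-[(1S,2R,3R,5S)-2-[(1R)-1-(tert-butyldimethylsilyloxy)prop-2-en-1-yl]-3,5-dihydroxy-1-methyl-3-(propan-2-yl)cyclopentyl]-N-methoxy-N-methylacetamide | O[C@H]1C[C@@](O)(C(C)C)[C@@H]([C@H](O[Si](C)(C)C(C)(C)C)C=C)[C@]1(C)CC(=O)N(C)OC | intermediate
18 | isopropenylmagnesium bromide | CC(=C)[Mg]Br | starting material
19 | 1-[(1S,2R,3R,5S)-2-[(1R)-1-(tert-butyldimethylsilyloxy)prop-2-en-1-yl]-3,5-dihydroxy-1-methyl-3-(propan-2-yl)cyclopentyl]-3-methylbut-3-en-2-one | O[C@H]1C[C@@](O)(C(C)C)[C@@H]([C@H](O[Si](C)(C)C(C)(C)C)C=C)[C@]1(C)CC(=O)C(C)=C | intermediate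
20 | (1S,2S,3R,4R)-3-[(1R)-1-(tert-butyldimethylsilyloxy)prop-2-en-1-yl]-4-hydroxy-2-methyl-2-(3-methyl-2-oxobut-3-en-1-yl)-4-(propan-2-yl)cyclopentyl acetate | CC(=O)O[C@H]1C[C@@](O)(C(C)C)[C@@H]([C@H](O[Si](C)(C)C(C)(C)C)C=C)[C@]1(C)CC(=O)C(C)=C | intermediate
21 | (1S,2S,3R,4R)-4-hydroxy-3-[(1R)-1-hydroxyprop-2-en-1-yl]-2-methyl-2-(3-methyl-2-oxobut-3-en-1-yl)-4-(propan-2-yl)cyclopentyl acetate | CC(=O)O[C@H]1C[C@@](O)(C(C)C)[C@@H]([C@H](O)C=C)[C@]1(C)CC(=O)C(C)=C | intermediate
22 | 4-hydroxybenzoic acid | OC(=O)c1ccc(O)cc1 | starting material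
23 | tert-butyldimethylsilyl 4-(tert-butyldimethylsilyloxy)benzoate (not isolated) | CC(C)(C)[Si](C)(C)OC(=O)c1ccc(O[Si](C)(C)C(C)(C)C)cc1 | intermediate
24 | 4-(tert-butyldimethylsilyloxy)benzoic acid | CC(C)(C)[Si](C)(C)Oc1ccc(cc1)C(O)=O | intermediate
25 | (1R)-1-[(1R,2S,3S,5R)-3-acetoxy-5-hydroxy-2-methyl-2-(3-methyl-2-oxobut-3-en-1-yl)-5-(propan-2-yl)cyclopentyl]prop-2-en-1-yl 4-(tert-butyldimethylsilyloxy)benzoate | CC(=O)O[C@H]1C[C@@](O)(C(C)C)[C@@H]([C@H](OC(=O)c2ccc(O[Si](C)(C)C(C)(C)C)cc2)C=C)[C@]1(C)CC(=O)C(C)=C | intermediate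
26 | (1S,3R,3aR,4R,8aS)-1-acetoxy-3-hydroxy-6,8a-dimethyl-7-oxo-3-(propan-2-yl)-1,2,3,3a,4,7,8,8a-octahydroazulen-4-yl 4-(tert-butyldimethylsilyloxy)benzoate | CC(=O)O[C@H]1C[C@@](O)(C(C)C)[C@H]2[C@H](OC(=O)c3ccc(O[Si](C)(C)C(C)(C)C)cc3)C=C(C)C(=O)C[C@]12C | intermediate
27 | (1S,3R,3aR,4R,8aS)-1-acetoxy-3-hydroxy-6,8a-dimethyl-7-oxo-3-(propan-2-yl)-1,2,3,3a,4,7,8,8a-octahydroazulen-4-yl 4-hydroxybenzoate (CNP0087181.1) | CC(=O)O[C@H]1C[C@@](O)(C(C)C)[C@H]2[C@H](OC(=O)c3ccc(O)cc3)C=C(C)C(=O)C[C@]12C | target

**Totals**

Total step count: 16. Longest linear sequence: 15 steps (steps 1–12 and 14–16); step 13 is a one-step side branch.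

**Steps most likely to fail**

Step 7. Hydroperoxide may add too slowly to C3, a β,β-disubstituted enone carbon flanked by the isopropyl group and the C4 side chain. During long exposure to base, γ-deprotonation at C4 could then lead to loss of the silyloxy group or to C4 epimerisation. The fallback sets out from 14 and replaces the oxygen nucleophile by a boron one. Copper-catalysed conjugate borylation (CuCl, NaOtBu, a bisphosphine or N-heterocyclic carbene ligand, B2pin2, MeOH, THF) should deliver boron to C3 on the face opposite the C4 side chain and give the β-boryl ketone F1. Oxidation with NaBO3·4H2O in THF/H2O exchanges boron for hydroxyl with retention and comes back to the route at 16, so that 15 and the SmI2 step are bypassed.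

Step 6. Alkylation of the fully substituted, crowded C10 enolate by the bromoacetamide may be sluggish, so that proton transfer to the enolate or O-alkylation competes. The fallback sets out from 11 and uses a more reactive allylic electrophile. The same lithium enolate is alkylated with prenyl bromide, again opposite the C4 side chain, to give the prenyl ketone F2. Selective ozonolysis of the electron-rich trisubstituted alkene (O3, pyridine, CH2Cl2, −78 °C, Sudan Red 7B as end-point indicator, then Me2S) should spare the vinyl group and the enone and give the aldehyde F3. Pinnick oxidation (NaClO2, NaH2PO4, 2-methylbut-2-ene, t-BuOH/H2O) gives the carboxylic acid F4. Coupling of the acid with N,O-dimethylhydroxylamine hydrochloride (EDC·HCl, iPr2NEt, CH2Cl2) comes back to the route at 14.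

Step 15. The ruthenium alkylidene formed at the vinyl group may fail to engage the electron-poor 1,1-disubstituted enone alkene, so that intermolecular dimerisation at the vinyl group or catalyst decay outruns ring closure. The fallback sets out from 25 and keeps the same ring-closing disconnection at a lower oxidation level. Luche reduction (NaBH4, CeCl3·7H2O, MeOH, −78 °C) of the C8 ketone gives the allylic alcohol F5 as a mixture of C8 epimers, whose isopropenyl carbinol alkene is a more willing metathesis partner. Ring closure with the same catalyst should give the cycloheptenol F6. Oxidation of this allylic alcohol with MnO2 in CH2Cl2 comes back to the route at 26.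

**Further compounds**

F1 | step 7 | C3 pinacol boronate of ketone 16 (boron in place of the C3 hydroxyl on the same face) | O=C1C[C@@](B2OC(C)(C)C(C)(C)O2)(C(C)C)[C@@H]([C@H](O[Si](C)(C)C(C)(C)C)C=C)[C@]1(C)CC(=O)N(C)OC
F2 | step 6 | C10 prenyl analogue of enone 14 (3-methylbut-2-en-1-yl in place of the acetamide arm) | O=C1C=C(C(C)C)[C@@H]([C@H](O[Si](C)(C)C(C)(C)C)C=C)[C@]1(C)CC=C(C)C
F3 | step 6 | C8 aldehyde (2-oxoethyl arm on C10 of the enone) | O=C1C=C(C(C)C)[C@@H]([C@H](O[Si](C)(C)C(C)(C)C)C=C)[C@]1(C)CC=O
F4 | step 6 | C8 carboxylic acid (carboxymethyl arm on C10 of the enone) | O=C1C=C(C(C)C)[C@@H]([C@H](O[Si](C)(C)C(C)(C)C)C=C)[C@]1(C)CC(O)=O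
F5 | step 15 | C8 allylic alcohol of diene 25 (both C8 epimers) | CC(=O)O[C@H]1C[C@@](O)(C(C)C)[C@@H]([C@H](OC(=O)c2ccc(O[Si](C)(C)C(C)(C)C)cc2)C=C)[C@]1(C)CC(O)C(C)=C
F6 | step 15 | C8 allylic alcohol of ring-closed 26 (both C8 epimers) | CC(=O)O[C@H]1C[C@@](O)(C(C)C)[C@H]2[C@H](OC(=O)c3ccc(O[Si](C)(C)C(C)(C)C)cc3)C=C(C)C(O)C[C@]12C
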